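Readings and results are calculated for an exercise.

The pitfall is to count the 1.50 equivalents of activator in this flask as available to the substrate. Saturday's run charged substrate and activator equally, yet 15.8% of its substrate, 0.0948 M, still stands at 3.00 h, somewhat above its 0.080 M of protic impurity.

| flask | substrate | activator | protic impurity | remark | time |
|---|---|---|---|---|---|
| Tuesday's | 0.27 M | 0.60 M | 0.080 M | run made earlier |  |
| Saturday's | 0.60 M | 0.60 M | 0.080 M | run made earlier |  |
| Thursday's | 0.40 M | 0.60 M | 0.040 M | run made earlier |  |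
| flask | 0.40 M | 0.600 M | 0.0800 M |  | 3.0 h |

| run | time / h | activated form / % | substrate / % | ring / % | open dimer / % |
|---|---|---|---|---|---|
| Tuesday's | 0.417 | 6.9 | 21.8 | 70.2 | 0.9 |
| Tuesday's | 1.00 | 0.6 | 5.9 | 90.4 | 2.7 |
| Tuesday's | 2.00 | 0 | 1.6 | 96.2 | 1.9 |
| Tuesday's | 3.00 | 0 | 1.4 | 97.9 | 1.9 |
| Saturday's | 0.250 | 11.0 | 44.7 | 41.6 | 2.8 |
| Saturday's | 0.500 | 3.2 | 30.3 | 62.5 | 3.3 |
| Saturday's | 1.33 | 0.6 | 18.4 | 77.7 | 5.0 |
| Saturday's | 3.00 | 0 | 15.8 | 80.8 | 5.0 |
| Thursday's | 0.250 | 13.6 | 38.6 | 47.2 | 1.6 |
| Thursday's | 0.500 | 4.6 | 20.8 | 72.1 | 2.9 |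
| Thursday's | 1.33 | 0.8 | 6.9 | 91.4 | 2.9 |
| Thursday's | 3.00 | 0.4 | 1.0 | 95.2 | 2.6 |

(scatter of a reading: 0.5 percentage points)

- percentages count the substrate that a species holds: one open dimer counts as two
- the earlier runs were read with a standard deviation of 0.5 percentage points

- the largest share of what was charged as substrate, at 3.0 h belongs to (substrate / open dimer / activated form / ring)
- the largest share itself, whichever of these holds it, in percent of the substrate charged

So I compare two amounts, the substrate charged and the usable activator, and carry their ratio, the load c(substrate)/(c(activator) − c(protic impurity)), 0.769 in this flask. Thursday's load of 0.714 leaves 1.0% of substrate at 3.00 h, while Saturday's load of 1.15 is above one. The flask's load is below one, so I expect ring to lead. Interpolating linearly in the load between Thursday's 95.2% and Saturday's 80.8% of ring, I commit to 93.4%.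

The forecast says ring at 94.5%, reckoned on “0.52 M usable activator”. The flask gives ring at 94.3%.

    substrate + activator → activated form (k = 0.00250 L mol⁻¹ s⁻¹)
    activated form → ring (k = 0.00330 s⁻¹)
    substrate + activated form → open dimer (k = 3.10 × 10⁻⁴ L mol⁻¹ s⁻¹)
    activator + protic impurity → quenched reagent (k = 0.00110 L mol⁻¹ s⁻¹)
    activator → decomposed reagent (k = 7.90 × 10⁻⁵ s⁻¹)

At a load of 0.769, this flask's activator goes to substrate 6.5 times as fast as into decomposed reagent at 0.157 h, and by 3.00 h quenched and decomposed reagent together hold 0.175 M, more than the impurity charged, while 6.99% of the activator remains. A further flask, like this one but charged with 1.6 M of substrate, has a load of 3.08, and at 3.00 h its activator stands at 0%, its ring at 32.2% and its substrate at 60.8%.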